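**Retrosynthetic overview**
- The methylene bridge is cut last: the target comes from a photochemically generated chromene o-quinone methide (from an aryl Mannich base) and the enantiopure acylfilicinic acid half.
- The chromene half comes from butyrylphloroglucinol and prenal (Knoevenagel condensation, then oxa-6π closure of the pyran onto the bought arene).
- The acylfilicinic ring comes from a Dieckmann closure of a 3,5,7-triketo ester, made from a quaternary (R)-α-geranyl-α-methyl acetoacetate and diketene.
- That keto ester comes from ethyl (S)-3-hydroxybutanoate by two Fráter–Seebach alkylations (geranyl, then methyl) and oxidation; the bought carbinol centre sets the quaternary carbon and is then erased.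
- Ring order: filicinic carbocycle (convergent branch A), pyran of the chromene (branch B), then union of the halves.

Assumption: enolised trione rings are drawn in the tautomer of the target SMILES, in which the single stereocentre is R; "geranyl" means (2E)-3,7-dimethylocta-2,6-dien-1-yl.

**Step 1**
Reactants: 1 ethyl (3S)-3-hydroxybutanoate; 2 geranyl bromide
Product: 3 ethyl (2S,3S)-2-geranyl-3-hydroxybutanoate
Conditions: LDA (2.2 eq), THF, −78 → −20 °C; 2 (1.1 eq), DMPU, −78 → 0 °C; aqueous quench
Reagents that add atoms: none
Why: Fráter–Seebach alkylation, in which the chelated lithium alkoxide–enolate dianion is attacked by geranyl bromide (SN2, E-alkene retained) on the face anti to the C3 methyl of the chelate ring, so the bought (3S) carbinol sets C2 as 2S (anti, typically ≥95:5).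

**Step 2**
Reactants: 3 ethyl (2S,3S)-2-geranyl-3-hydroxybutanoate
Product: 4 ethyl (2R,3S)-2-geranyl-3-hydroxy-2-methylbutanoate
Conditions: LDA (2.5 eq), THF, −78 → 0 °C; MeI (3 eq), DMPU, −78 → −10 °C; aqueous quench
Reagents that add atoms: iodomethane, CI
Why: second Fráter–Seebach alkylation, in which the tetrasubstituted chelated dianion is again methylated from the face anti to the C3 methyl, so the quaternary carbon forms as 2R under control of the (3S) carbinol; the minor C2 epimer is a diastereomer and is removed by chromatography.

**Step 3**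
Reactants: 4 ethyl (2R,3S)-2-geranyl-3-hydroxy-2-methylbutanoate
Product: 5 ethyl (2R)-2-geranyl-2-methyl-3-oxobutanoate
Conditions: Dess–Martin periodinane (1.3 eq), CH2Cl2, 0 °C → rt
Reagents that add atoms: none
Why: Dess–Martin oxidation of the secondary alcohol under neutral conditions (no retro-aldol) erases the controlling carbinol centre, while the quaternary (R) centre has no α-hydrogen and cannot epimerise.

**Step 4**
Reactants: 5 ethyl (2R)-2-geranyl-2-methyl-3-oxobutanoate; 6 diketene
Product: 8 (4R)-2-acetyl-4-geranyl-3,5-dihydroxy-4-methylcyclohexa-2,5-dien-1-one, via triketo ester 7 (not isolated)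
Conditions: LDA (1.05 eq), THF, −78 °C; 6 (1.1 eq), −78 → −20 °C; t-BuOK (2.5 eq), 0 → 40 °C; 1 M HCl
Reagents that add atoms: none
Why: C-acetoacetylation of the only possible enolate (the acetyl CH3) by acyl–oxygen opening of diketene gives 7, whose internal C6 carbanion closes onto the ethyl ester (Dieckmann/Claisen cyclisation of a 3,5,7-triketo ester); the competing aldol mode through C2 is blocked because C2 is quaternary, so the acetyl group lands next to the ester-derived carbonyl and the stereocentre is carried through untouched.

**Step 5**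
Reactants: 9 1-(2,4,6-trihydroxyphenyl)butan-1-one; 10 3-methylbut-2-enal
Product: 12 1-(5,7-dihydroxy-2,2-dimethyl-2H-chromen-6-yl)butan-1-one, via dienone 11 (not isolated)
Conditions: 10 (1.1 eq), ethylenediammonium diacetate (10 mol %), toluene, 100 °C
Reagents that add atoms: none
Why: amine-catalysed Knoevenagel condensation at a free ring carbon gives dienone 11, which closes by oxa-6π electrocyclisation through the non-chelated 4-oxygen (para to the acyl group) to the 6-acyl chromene; the 8-acyl regioisomer from closure through a 2-OH is expected to be minor and is separated by chromatography.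

**Step 6**
Reactants: 12 1-(5,7-dihydroxy-2,2-dimethyl-2H-chromen-6-yl)butan-1-one
Product: 13 1-[8-[(dimethylamino)methyl]-5,7-dihydroxy-2,2-dimethyl-2H-chromen-6-yl]butan-1-one
Conditions: Eschenmoser's salt (1.05 eq), CH2Cl2/MeCN, 0 °C → rt; aq NaHCO3
Reagents that add atoms: N,N-dimethylmethyleneiminium iodide (Eschenmoser's salt), C=[N+](C)C.[I-]
Why: Mannich reaction (electrophilic aromatic substitution by the preformed iminium ion) at C8, the only unsubstituted and doubly ortho-oxygenated ring carbon, which is far more nucleophilic than the chromene alkene.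

**Step 7**
Reactants: 13 1-[8-[(dimethylamino)methyl]-5,7-dihydroxy-2,2-dimethyl-2H-chromen-6-yl]butan-1-one; 8 (4R)-2-acetyl-4-geranyl-3,5-dihydroxy-4-methylcyclohexa-2,5-dien-1-one
Product: 15 CNP0203748.1 (target), via o-quinone methide 14 (not isolated)
Conditions: 8 (1.2 eq), degassed MeCN (0.02 M), 365 nm LEDs, FEP flow coil, 10 °C, Ar
Reagents that add atoms: none
Why: Proposed new method: the acidic trione 8 (pKa about 4–5) protonates the benzylic amine of 13 to give a contact ion pair, 365 nm excitation of the o-hydroxybenzylammonium chromophore triggers excited-state proton transfer and C–N heterolysis to o-quinone methide 14, and the paired enolate of 8 adds through its only free ring carbon before the partners diffuse apart, rearomatisation giving the methylene bridge at a temperature where base- or heat-induced scrambling of methylene-bis-phloroglucinols does not occur; the closest known reaction types are photodeamination of o-hydroxybenzyl Mannich bases and ammonium salts to o-quinone methides with nucleophile trapping, and the thermal Mannich-base union of acylphloroglucinols, neither shown for a chelated acyl-chromene donor with a filicinic-acid carbon nucleophile; no stereocentre is formed and the non-enolisable (R) centre of 8 is untouched.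

**Compound list**
1 | ethyl (3S)-3-hydroxybutanoate | C[C@H](O)CC(=O)OCC | starting material
2 | geranyl bromide, (2E)-1-bromo-3,7-dimethylocta-2,6-diene | CC(C)=CCC/C(C)=C/CBr | starting material
3 | ethyl (2S,3S)-2-geranyl-3-hydroxybutanoate | C[C@H](O)[C@H](C/C=C(\C)CCC=C(C)C)C(=O)OCC | intermediate
4 | ethyl (2R,3S)-2-geranyl-3-hydroxy-2-methylbutanoate | C[C@H](O)[C@@](C)(C/C=C(\C)CCC=C(C)C)C(=O)OCC | intermediate
5 | ethyl (2R)-2-geranyl-2-methyl-3-oxobutanoate | CC(=O)[C@@](C)(C/C=C(\C)CCC=C(C)C)C(=O)OCC | intermediate
6 | diketene, 4-methylideneoxetan-2-one | C=C1CC(=O)O1 | starting material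
7 | ethyl (2R)-2-geranyl-2-methyl-3,5,7-trioxooctanoate (present as its enolate) | CC(=O)CC(=O)CC(=O)[C@@](C)(C/C=C(\C)CCC=C(C)C)C(=O)OCC | intermediate
8 | (4R)-2-acetyl-4-geranyl-3,5-dihydroxy-4-methylcyclohexa-2,5-dien-1-one | O=C1C=C(O)[C@@](C)(C/C=C(\C)CCC=C(C)C)C(O)=C1C(C)=O | intermediate
9 | 1-(2,4,6-trihydroxyphenyl)butan-1-one (butyrylphloroglucinol) | CCCC(=O)c1c(O)cc(O)cc1O | starting material
10 | 3-methylbut-2-enal (prenal) | CC(C)=CC=O | starting material
11 | 4-butanoyl-3,5-dihydroxy-6-(3-methylbut-2-en-1-ylidene)cyclohexa-2,4-dien-1-one | CCCC(=O)C1=C(O)C(=CC=C(C)C)C(=O)C=C1O | intermediate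
12 | 1-(5,7-dihydroxy-2,2-dimethyl-2H-chromen-6-yl)butan-1-one | CCCC(=O)c1c(O)cc2OC(C)(C)C=Cc2c1O | intermediate
13 | 1-[8-[(dimethylamino)methyl]-5,7-dihydroxy-2,2-dimethyl-2H-chromen-6-yl]butan-1-one | CCCC(=O)c1c(O)c(CN(C)C)c2OC(C)(C)C=Cc2c1O | intermediate
14 | 6-butanoyl-5-hydroxy-2,2-dimethyl-8-methylidene-2H-chromen-7(8H)-one | C=C1C(=O)C(C(=O)CCC)=C(O)C2=C1OC(C)(C)C=C2 | intermediate
15 | (4R)-2-acetyl-6-[(6-butanoyl-5,7-dihydroxy-2,2-dimethyl-2H-chromen-8-yl)methyl]-4-geranyl-3,5-dihydroxy-4-methylcyclohexa-2,5-dien-1-one (CNP0203748.1) | CCCC(=O)c1c(O)c2c(c(CC3=C(O)[C@@](C)(C/C=C(\C)CCC=C(C)C)C(O)=C(C(C)=O)C3=O)c1O)OC(C)(C)C=C2 | target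

**Totals**
Total steps: 7. Longest linear sequence: 5 (steps 1, 2, 3, 4, 7).

**Three steps most likely to fail**

Step 7 (the proposed new step). The chelated aryl ketone can relax by excited-state proton transfer to the carbonyl, giving a low quantum yield, and the chromene can open reversibly under light. The fallback uses known chemistry and reverses the roles of the halves. It sets out from 8, which is treated with Eschenmoser's salt (CH2Cl2, 0 °C, then aq NaHCO3) to give the filicinic Mannich base (4R)-2-acetyl-6-[(dimethylamino)methyl]-4-geranyl-3,5-dihydroxy-4-methylcyclohexa-2,5-dien-1-one F1. Heating F1 with chromene 12 in dioxane at 80 °C expels the amine thermally to give the exo-methylene trione, to which 12 adds through C8, its only free ring carbon. This comes back to the route at 15 and makes 13 unnecessary.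

Step 4. Diketene may acylate the enolate on oxygen, or the Dieckmann closure onto the neopentyl-type ester may be slow. The fallback sets out from 5, which with LDA and TMSCl (THF, −78 °C) gives the silyl enol ether ethyl (2R)-2-geranyl-2-methyl-3-(trimethylsilyloxy)but-3-enoate F2. Heating F2 with 2,2,6-trimethyl-4H-1,3-dioxin-4-one in toluene at 110 °C generates acetylketene, which adds in a [4+2] hetero-Diels–Alder reaction to give the silyl ketal ethyl (2R)-2-geranyl-2-[6-methyl-4-oxo-2-(trimethylsilyloxy)-3,4-dihydro-2H-pyran-2-yl]propanoate F3. K2CO3 in MeOH removes silicon and opens the ring to triketo ester 7, isolated this time, which is cyclised with t-BuOK in THF as in step 4. This comes back to the route at 8.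

Step 5. The pyran may close onto a 2-OH instead of the 4-OH (giving the 8-acyl chromene), and double annulation is possible. The fallback sets out from 9, whose most acidic, non-chelated 4-OH is alkylated with 3-chloro-3-methylbut-1-yne (CuCl2 cat., DBU, MeCN, 0 °C) to give the aryl propargyl ether 1-[2,6-dihydroxy-4-(2-methylbut-3-yn-2-yloxy)phenyl]butan-1-one F4. Heating F4 in xylene at 140 °C (aromatic propargyl Claisen rearrangement, 1,5-H shift, oxa-6π closure) can build the pyran only on the 4-oxygen, and both ortho carbons are equivalent. This comes back to the route at 12 as a single regioisomer.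

**Further compounds**
F1 | step 7 | (4R)-2-acetyl-6-[(dimethylamino)methyl]-4-geranyl-3,5-dihydroxy-4-methylcyclohexa-2,5-dien-1-one | CN(C)CC1=C(O)[C@@](C)(C/C=C(\C)CCC=C(C)C)C(O)=C(C(C)=O)C1=O
F2 | step 4 | ethyl (2R)-2-geranyl-2-methyl-3-(trimethylsilyloxy)but-3-enoate | C=C(O[Si](C)(C)C)[C@@](C)(C/C=C(\C)CCC=C(C)C)C(=O)OCC
F3 | step 4 | ethyl (2R)-2-geranyl-2-[6-methyl-4-oxo-2-(trimethylsilyloxy)-3,4-dihydro-2H-pyran-2-yl]propanoate (mixture at the ketal carbon) | CCOC(=O)[C@](C)(C/C=C(\C)CCC=C(C)C)C1(O[Si](C)(C)C)CC(=O)C=C(C)O1
F4 | step 5 | 1-[2,6-dihydroxy-4-(2-methylbut-3-yn-2-yloxy)phenyl]butan-1-one | CCCC(=O)c1c(O)cc(OC(C)(C)C#C)cc1O
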